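**Assumption:** commercial (2S)-naringenin is used at high ee, and NIS iodinates the A-ring C6 and C8 positions before the B ring.

## Retrosynthetic overview
- The target (a 5-hydroxy-2,2-dimethylchromene fused on the B ring at C2'/C3') comes from its 7,4'-diacetate after removal of the A-ring iodine blockers and deacetylation.
- The pyran ring is formed last. The C2'–O bond comes from anodic dehydrogenative C–H/O–H etherification of a 3'-(3-hydroxy-3-methylbut-1-enyl) arene.
- That styrenyl alcohol comes from a Heck coupling of the 3'-iodide, which comes from iodination of (2S)-naringenin.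
- The only stereocenter, C2 (S), is carried untouched from (2S)-naringenin. Ring order: A/C rings are in the starting material, and the chromene ring is made last.

## Route

**Step 1**
Reactants: 1 (2S)-naringenin; 2 N-iodosuccinimide
Product: 3 (2S)-5,7,4'-trihydroxy-6,8,3'-triiodoflavanone
Conditions: NIS (3.1 equiv), MeCN, 0 °C → rt, dark
Reagents that add atoms: NIS, O=C1CCC(=O)N1I
Why: Electrophilic aromatic iodination. The A-ring C6 and C8 positions react first, and the B ring is then iodinated ortho to the 4'-OH. The A-ring iodides block the A ring for later steps. C2 is not touched, and the conditions are acidic or neutral, so it does not racemize.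

**Step 2**
Reactants: 3; 4 acetic anhydride
Product: 5 (2S)-7,4'-diacetoxy-5-hydroxy-6,8,3'-triiodoflavanone
Conditions: Ac2O (2.3 equiv), pyridine, cat. DMAP, CH2Cl2, 0 °C → rt
Reagents that add atoms: Ac2O, CC(=O)OC(C)=O
Why: O-Acylation. The 5-OH stays free because it is hydrogen-bonded to the C4 carbonyl. Acetylation of the 7- and 4'-OH groups removes the oxidizable phenols needed for the later anodic step. No stereocenter is formed or affected.

**Step 3**
Reactants: 5; 6 2-methylbut-3-en-2-ol
Product: 7 (2S)-7,4'-diacetoxy-5-hydroxy-6,8-diiodo-3'-[(E)-3-hydroxy-3-methylbut-1-enyl]flavanone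
Conditions: 6 (1.5 equiv), Pd(OAc)2 (5 mol%), nBu4NCl, NaHCO3, DMF, 50 °C
Reagents that add atoms: 2-methylbut-3-en-2-ol, C=CC(C)(C)O
Why: Mizoroki–Heck reaction under Jeffery conditions. The B-ring C–I bond is unhindered and reacts selectively over the two di-ortho-substituted A-ring C–I bonds. The carbinol carbon has no hydrogen, so β-H elimination gives the styrene rather than a ketone. The mild base and low temperature protect C2 from ring-opening.

**Step 4**
Reactants: 7
Product: 8 (2S)-7,4'-diacetoxy-5-hydroxy-6,8-diiodo-flavanone fused at C2'/C3' with a 2,2-dimethyl-2H-chromene ring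
Conditions: graphite anode | Pt cathode, nBu4NBF4, HFIP/CH2Cl2 (1:4), 2,6-di-tert-butylpyridine (0.5 equiv), 3 mA, rt (2.3 F/mol)
Reagents that add atoms: none (H2 is lost at the cathode)
Why: Proposed new method: the closest known reactions are electro-oxidative intramolecular arene C–H etherification and anodic olefin–alcohol coupling.
- The styrenyl arene is the most easily oxidized unit and gives a radical cation.
- Alkene radical cations rotate freely, so the E alkene equilibrates to the Z geometry the ring closure requires.
- The tertiary alcohol then adds to C2', which is ortho to the vinyl group.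
- The resulting cyclohexadienyl radical is delocalized onto the vinyl group, so it is stabilized.
- A second oxidation and loss of H+ rearomatize the ring and give the chromene.
- The 4'-OAc group suppresses ipso capture at C4'. The cathode evolves H2 from HFIP.
- C2 is not involved and no new stereocenter forms.

**Step 5**
Reactants: 8
Product: 9 (2S)-7,4'-diacetoxy-5-hydroxy-flavanone fused with the 2,2-dimethylchromene (A-ring iodides removed)
Conditions: fac-Ir(ppy)3 (1 mol%), Hantzsch ester (3 equiv), DMF, blue LEDs, rt
Reagents that add atoms: none (the Hantzsch ester only supplies hydrogen)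
Why: Photoredox hydrodeiodination. The excited iridium complex reduces the aryl iodides, the aryl radicals abstract H, and the chromene alkene and C2 are untouched.

**Step 6**
Reactants: 9
Product: 10 Sanggenone H, (2S)-5,7,4'-trihydroxy flavanone with the 2,2-dimethyl-2H-chromene fused at C2'/C3'
Conditions: NH4OAc (10 equiv), MeOH/H2O (9:1), 40 °C
Reagents that add atoms: none
Why: Near-neutral aminolysis and transesterification of the two aryl acetates. The 5-OH was never acylated. The avoidance of strong base prevents flavanone ring-opening and racemization at C2, and the chromene survives.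

## Compound list
1 | (2S)-naringenin | Oc1ccc(cc1)[C@@H]1CC(=O)c2c(O)cc(O)cc2O1 | starting material
2 | N-iodosuccinimide | O=C1CCC(=O)N1I | starting material (reagent)
3 | (2S)-6,8,3'-triiodonaringenin | Oc1ccc(cc1I)[C@@H]1CC(=O)c2c(O)c(I)c(O)c(I)c2O1 | intermediate
4 | acetic anhydride | CC(=O)OC(C)=O | starting material (reagent)
5 | 7,4'-di-O-acetyl-6,8,3'-triiodonaringenin | CC(=O)Oc1ccc(cc1I)[C@@H]1CC(=O)c2c(O)c(I)c(OC(C)=O)c(I)c2O1 | intermediate
6 | 2-methylbut-3-en-2-ol | C=CC(C)(C)O | starting material (reagent)
7 | Heck product | CC(=O)Oc1ccc(cc1/C=C/C(C)(C)O)[C@@H]1CC(=O)c2c(O)c(I)c(OC(C)=O)c(I)c2O1 | intermediate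
8 | chromene diiodo diacetate | CC1(C)C=Cc2c(OC(C)=O)ccc([C@@H]3CC(=O)c4c(O)c(I)c(OC(C)=O)c(I)c4O3)c2O1 | intermediate
9 | chromene diacetate | CC1(C)C=Cc2c(OC(C)=O)ccc([C@@H]3CC(=O)c4c(O)cc(OC(C)=O)cc4O3)c2O1 | intermediate
10 | Sanggenone H | CC1(C)C=Cc2c(O)ccc([C@@H]3CC(=O)c4c(O)cc(O)cc4O3)c2O1 | target

## Totals
Total steps: 6. Longest linear sequence: 6 (from 1).

## Three steps most likely to fail
1. **Step 4 (the proposed new step).** Capture at C2' may lose to ipso capture at C4', to neighboring-group capture by the 4'-acetate, or to acid-promoted ionization of the tertiary allylic alcohol.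
   Fallback (known chemistry, different approach): convert the 3'-iodide to 3'-acetyl (Stille with (1-ethoxyvinyl)tin, then hydrolysis). Hydroxylate C2' with Ru(OAc)2(p-cymene)/PIFA ketone-directed C–H hydroxylation. Then run the Kabbe condensation (acetone/pyrrolidine), NaBH4 reduction and TsOH dehydration to the chromene.
2. **Step 1.** Triiodination may give over-iodination of the B ring (3',5'-diiodide) or partial racemization.
   Fallback: deactivate the A ring by BF2 chelation of the 5-OH/C4 carbonyl, then mono-iodinate the B ring with NIS. This removes the need for the A-ring iodides and for Step 5.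
3. **Step 3.** The Heck coupling may lose chemoselectivity to the A-ring iodides, or the base and heat may erode the ee.
   Fallback: Sonogashira coupling with 2-methylbut-3-yn-2-ol at room temperature, followed by Z-selective Zn(Cu/Ag) reduction, which gives the Z-alkenol directly.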